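**Numbering used throughout:** 1 methyl vanillate; 2 iodinated ring A phenol; 3 vanillin; 4 O-mesylvanillin; 5 triethyl phosphonoacetate; 6 ring B ethyl cinnamate; 7 ring B cinnamyl alcohol; 8 ring B cinnamyl methyl carbonate; 9 lithium aryloxide of 2 (formed in the flask); 10 aryl 1-arylallyl ether, the cyclization precursor; 11 C9 hydroperoxide (formed in the flask); 12 O-mesylcurlignan; 13 curlignan.

## Analysis of the target

Curlignan (13) is a neolignan built on a 2,3-dihydro-1-benzofuran: ring A (C3a, C4–C7, C7a) carries a methyl ester at C5 and a methoxy group at C7, and the heterocycle (O1, C2, C3) carries a 4-hydroxy-3-methoxyphenyl group (ring B) at C2 and a hydroxymethyl arm (C9) at C3. The only stereocentres are the neighbours C2 (S) and C3 (R), which place ring B and C9 trans across the C2–C3 bond; trans is the relaxed arrangement, so the absolute configuration is the harder half of the problem. C2 is the weak point: it is a benzylic aryl-ether carbon para to a free phenol, so acid, strong base or heat can open the O1–C2 bond through a quinone methide of ring B and erase the centre. The other sensitive groups are a methyl ester that must stay an ester beside a primary alcohol, and a free phenol that would interfere with bases, metals and radicals if left bare. The synthesis is demanding in economy, not in size: C2 has to be fixed as one enantiomer on an ether oxygen, C3 has to follow it, and C9 should arrive at the alcohol oxidation level so that it never has to be told apart from the C5 ester. The plan rests on the fact that C3 is bonded at once to C3a of ring A, to the oxygen-bearing C2 and to the CH2–O carbon C9: read backwards, C3 and C9 are the two carbons of a vinyl group on an aryl 1-arylallyl ether, C3 waiting for a radical centred at C3a and C9 for an oxygen atom. Both aromatic rings are vanilloid, ring A a 5-substituted vanillate and ring B vanillin-derived, which fixes the starting materials.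

## Retrosynthetic reasoning

**13 to 12 (O–S bond of a sulfonate).** The ring B phenol is kept as its methanesulfonate until the last step. A free or alkylated phenol para to C2 would make the O1–C2 bond easy to ionize in every intermediate. The sulfonate withdraws electrons, is inert to hydride, bases, metal catalysis and radicals, and is removed by methoxide in methanol, which cannot change a methyl ester.

**12 to 10 (C3–C3a and C9–O, through 11).** These two bonds are cut together because C3 is the one carbon joined to both ring A and C9. The cut leaves an aryl iodide and a terminal alkene in 10, two groups that need no adjustment of oxidation level. The forward reaction closes the dihydrofuran ring, creates C3 and delivers C9 as an alcohol. It has to generate a radical at C3a, add it 5-exo to the vinyl group, capture oxygen from air at C9 (hydroperoxide 11, reduced in the flask to 12), and let the existing C2 centre place C9 trans to ring B.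

**10 to 2 and 8 (O1–C2, through 9).** O1–C2 is the only bond joining the two halves of 10. Cutting it gives phenol 2 (as its aryloxide 9) and the linear cinnamyl carbonate 8, both achiral. The forward reaction is an iridium-catalysed asymmetric allylic etherification, so the C2 stereocentre is created in the bond-forming event itself. It has to attack the aryl-bearing allyl terminus (branched ether), give one enantiomer, and accept an aryloxide flanked by iodine and methoxy.

**8 back to 3 and 5.** Carbonate 8 comes from allylic alcohol 7 by acylation, 7 from enoate 6 by hydride reduction, and the C=C bond of 6 from aldehyde 4 and phosphonate 5 by an E-selective olefination. Aldehyde 4 is vanillin 3 sulfonylated on oxygen; doing this first means no phenoxide is carried through the base and hydride steps.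

**2 to 1 (C–I bond).** The iodine that later becomes the radical site at C3a is introduced by electrophilic iodination of methyl vanillate 1, where the phenol directs to its only free ortho position.

## Alternatives that were turned down

**Alternative 1: three-component assembly on an alkenyl boronate.**
- Disconnection: C3–C3a and the bond from C2 to ring B are cut at once. This leaves C2–C3–C9 as the (E)-alkenyl pinacol boronate A2, ring A as the aryl triflate A3 and ring B as the aryllithium A4.
- Forward key step: A4 adds to boron of A2. The ate complex meets the arylpalladium species formed from A3 with Pd(OAc)2 and a chiral ferrocenyl bisphosphine of the MandyPhos family. Ring B shifts from boron to C2 while palladium bonds to C3, and reductive elimination closes C3–C3a to give the secondary boronate A1.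
- For it: both aryl–carbon bonds and both stereocentres arise in one catalytic, enantioselective operation, with the relative configuration fixed by anti addition across an E alkene. Here it is stronger than the chosen route, which controls C3 only through the substrate.
- Against it:
  - (a) A2 is a β-substituted alkenyl boronate with an allylic silyloxy group. Internal alkenes enter the metallate shift far less readily than vinyl boronates, direct transfer of the alkenyl group to palladium (a plain Suzuki coupling) competes, and the alkylpalladium at C3 has a β-oxygen on C9 and β-hydrogens.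
  - (b) A3 needs two neighbouring phenols of ring A to be told apart.
  - (c) A1 still lacks O1–C2. Oxidation of the C–B bond gives the benzylic alcohol with retention and a displacement by the ring A phenol would invert it, so closure has to run through the benzylic cation or quinone methide of ring B. The C2 information bought in the key step is then discarded and C3 alone directs the trans closure.
  - (d) Three protecting groups must be removed.
- Comparison: the overall length is similar (about nine operations), but the key step uses its least precedented substrate class. The chosen route makes O1–C2 first, under catalyst control, and uses one protecting group.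

**Alternative 2: benzannulation of ring A onto a preformed heterocycle.**
- Disconnection: C3a–C4 and C7a–C7 are cut. C4 to C7 with the ester and the methoxy group come from the 2-pyrone A6; O1, C2, C3, C3a and C7a come from the trans butyrolactone A8, used as its trimethylsilyl ketene acetal A7.
- Forward key step: A7 adds across C6 and C3 of A6 in an inverse-demand [4+2] reaction. Decarboxylative cycloreversion and elimination of the silyloxy group then aromatise ring A and give A5.
- For it: both stereocentres are secured in a trans lactone before the key step, which touches neither. On stereochemical risk in the key step it is stronger than the chosen route.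
- Against it: A6 is not commercial. Its 3-methoxy group makes the diene less electron-poor and crowds the terminus that must bond to the oxygen-bearing ketene acetal carbon, with regiochemistry resting on the C5 ester alone. A8 needs its own multi-step asymmetric synthesis with both oxygens protected. The final benzyl ether hydrogenolysis sits beside the hydrogenolysable O1–C2 bond.
- Comparison: the count is likely twelve or more steps against eight. The chosen route builds no aromatic ring and takes both rings from commodity vanilloids.

**Alternative 3: carbene insertion into the benzylic C–H bond of an aryl benzyl ether.**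
- Disconnection: C2–C3 is cut. C3 becomes the carbene carbon of the aryldiazoacetate A10 and C2 the methylene of a ring B benzyl ether on O1.
- Forward key step: Rh2(R-PTTL)4 releases nitrogen from A10 and the carbene inserts into one of the two enantiotopic benzylic C–H bonds, closing the ring to the cis ester A9 with C2 as required.
- For it: this is the ring-forming step with the closest precedent for cis-2-aryl-2,3-dihydrobenzofuran-3-carboxylates, and it sets both centres under catalyst control. On precedent and on enantiocontrol in the ring-forming step it is at least as strong as the chosen key step.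
- Against it: C3 comes out cis and at the ester oxidation level. Epimerisation next to the ester passes through an enolate that can expel O1 from C2, which would erase C2. Ring A cannot carry its C5 ester while the C3 ester is reduced, hence the bromine in A9 and a late methoxycarbonylation with Pd(OAc)2, a bisphosphine and carbon monoxide. Debenzylation with H2 over Pd/C competes with cleavage of O1–C2. A10 needs a homologated ring A arylacetate, etherification and diazo transfer.
- Comparison: at least four steps follow the key step and about ten or eleven are needed overall. The chosen route gets the trans relationship and C9 as an alcohol directly from ring closure and needs one deprotection afterwards.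

Key step: step 7

Assumption: the (Sa,Sc,Sc) phosphoramidite is taken to give the (S)-configured branched aryl ether, following the usual sense of induction of this catalyst family with cinnamyl carbonates and heteroatom nucleophiles; if the first run shows the opposite sense, the mirror-image ligand is used and nothing else changes.

## Route

Step 1
Reactants: 1 methyl vanillate (methyl 4-hydroxy-3-methoxybenzoate)
Product: 2 methyl 4-hydroxy-3-iodo-5-methoxybenzoate
Conditions: NIS, TFA (cat.), MeCN, rt
Reagents that add atoms: N-iodosuccinimide, O=C1CCC(=O)N1I
Why: Electrophilic aromatic iodination; the phenol is the strongest director and its para position is taken by the ester, so iodine enters the one free ortho position, the future C3a.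

Step 2
Reactants: 3 vanillin
Product: 4 4-formyl-2-methoxyphenyl methanesulfonate
Conditions: MsCl, Et3N, CH2Cl2, 0 °C to rt
Reagents that add atoms: methanesulfonyl chloride, CS(=O)(=O)Cl
Why: O-Sulfonylation of the phenol; the mesylate makes ring B mildly electron-poor and should stay inert to the base, hydride, metal and radical steps that follow.

Step 3
Reactants: 4 4-formyl-2-methoxyphenyl methanesulfonate; 5 triethyl phosphonoacetate
Product: 6 ethyl (E)-3-[3-methoxy-4-(methylsulfonyloxy)phenyl]prop-2-enoate
Conditions: NaH, THF, 0 °C to rt
Reagents that add atoms: none
Why: Horner–Wadsworth–Emmons olefination; the stabilised phosphonate anion adds to the aldehyde and the adduct collapses to the E enoate.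

Step 4
Reactants: 6 ethyl (E)-3-[3-methoxy-4-(methylsulfonyloxy)phenyl]prop-2-enoate
Product: 7 (E)-3-[3-methoxy-4-(methylsulfonyloxy)phenyl]prop-2-en-1-ol
Conditions: iBu2AlH (2.2 equiv), CH2Cl2, −78 °C; aq. potassium sodium tartrate
Reagents that add atoms: none
Why: 1,2-Reduction of the conjugated ester by the electrophilic hydride iBu2AlH at low temperature gives the allylic alcohol and leaves the alkene alone; an aryl sulfonate is not expected to be reduced under these conditions.

Step 5
Reactants: 7 (E)-3-[3-methoxy-4-(methylsulfonyloxy)phenyl]prop-2-en-1-ol
Product: 8 methyl (E)-3-[3-methoxy-4-(methylsulfonyloxy)phenyl]prop-2-en-1-yl carbonate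
Conditions: ClCO2Me, pyridine, CH2Cl2, 0 °C
Reagents that add atoms: methyl chloroformate, COC(=O)Cl
Why: Acylation of the primary allylic alcohol installs the carbonate leaving group needed for the allylic substitution.

Step 6
Reactants: 2 methyl 4-hydroxy-3-iodo-5-methoxybenzoate; 8 methyl (E)-3-[3-methoxy-4-(methylsulfonyloxy)phenyl]prop-2-en-1-yl carbonate
Product: 10 methyl 3-iodo-5-methoxy-4-{[(1S)-1-(3-methoxy-4-(methylsulfonyloxy)phenyl)prop-2-en-1-yl]oxy}benzoate, via lithium aryloxide 9 (not isolated)
Conditions: 2 (1.5 equiv), LiN(SiMe3)2, THF, 0 °C; then 8, [Ir(cod)Cl]2 (2 mol %), (Sa,Sc,Sc)-O,O′-(1,1′-binaphthalene-2,2′-diyl) N,N-bis(1-phenylethyl)phosphoramidite (4 mol %), THF, rt to 50 °C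
Reagents that add atoms: none
Why: Iridium-catalysed asymmetric allylic etherification: the catalyst formed from [Ir(cod)Cl]2 and the phosphoramidite ionises the linear carbonate to an allyl complex, which aryloxide 9 attacks at the aryl-bearing terminus to give the branched ether, the ligand shielding one face of the allyl unit and so setting C2 as S. The electron-withdrawing mesylate on ring B slows re-ionisation of the product, which protects both the branched constitution and the configuration.

Step 7
Reactants: 10 methyl 3-iodo-5-methoxy-4-{[(1S)-1-(3-methoxy-4-(methylsulfonyloxy)phenyl)prop-2-en-1-yl]oxy}benzoate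
Product: 12 methyl (2S,3R)-3-(hydroxymethyl)-7-methoxy-2-[3-methoxy-4-(methylsulfonyloxy)phenyl]-2,3-dihydro-1-benzofuran-5-carboxylate, via primary hydroperoxide 11 (not isolated)
Conditions: Bu3SnH (2.5 equiv, syringe pump), stream of dry air, PhMe (0.01 M), 0 °C to rt; then PPh3, rt
Reagents that add atoms: dioxygen (from dry air), O=O
Why: Tributylstannyl radicals, started by slow autoxidation of Bu3SnH in air, abstract iodine from 10 and give the σ-aryl radical at C3a. This radical adds to the internal vinyl carbon in a 5-exo-trig closure that forms C3–C3a and the dihydrofuran ring, and it should do so far faster than it is reduced by the dilute Bu3SnH or captured by oxygen. The primary radical left at C9 is then taken by dissolved O2, the peroxyl radical carries the chain by taking hydrogen from Bu3SnH to give hydroperoxide 11, and PPh3 reduces 11 to the alcohol in the same flask. The closest known reaction type is the oxygenative cyclization of 2-iodophenyl allyl ethers with Bu3SnH under air, which gives 3-(hydroxymethyl)-2,3-dihydrobenzofurans. The new stereocentre C3 is set by the existing C2 centre: in the chair-like 5-exo transition state the ring B aryl group sits pseudo-equatorial, so C9 ends up trans to it and the 2S centre should lead to 3R. The step needs 5-exo over 6-endo closure (secured by the short C–O–C tether and the unsubstituted internal alkene carbon), oxygen capture over hydrogen transfer at C9 (secured by slow addition of Bu3SnH into air-saturated solution), and an intact C2 centre (secured by the mesylate, which disfavours ionisation of the ether, and by the poor geometry of a 1,4-hydrogen shift from C2 to the aryl radical).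

Step 8
Reactants: 12 methyl (2S,3R)-3-(hydroxymethyl)-7-methoxy-2-[3-methoxy-4-(methylsulfonyloxy)phenyl]-2,3-dihydro-1-benzofuran-5-carboxylate
Product: 13 curlignan, methyl (2S,3R)-2-(4-hydroxy-3-methoxyphenyl)-3-(hydroxymethyl)-7-methoxy-2,3-dihydro-1-benzofuran-5-carboxylate
Conditions: NaOMe (5 equiv), dry MeOH, 40–50 °C; then aq. NH4Cl
Reagents that add atoms: none
Why: Methanolysis of an aryl sulfonate: methoxide attacks the sulfonyl sulfur and the ring B phenoxide leaves, while exchange at the C5 methyl ester is degenerate because the nucleophile is methoxide in methanol. The excess methoxide should also consume the methyl methanesulfonate formed, so that it does not re-alkylate the phenoxide, and the temperature is kept low so that the liberated phenoxide does not open O1–C2.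

## Compound list

1 | methyl vanillate (methyl 4-hydroxy-3-methoxybenzoate) | COC(=O)c1ccc(O)c(OC)c1 | starting material
2 | methyl 4-hydroxy-3-iodo-5-methoxybenzoate | COC(=O)c1cc(I)c(O)c(OC)c1 | intermediate
3 | vanillin (4-hydroxy-3-methoxybenzaldehyde) | COc1cc(C=O)ccc1O | starting material
4 | 4-formyl-2-methoxyphenyl methanesulfonate | COc1cc(C=O)ccc1OS(C)(=O)=O | intermediate
5 | triethyl phosphonoacetate | CCOC(=O)CP(=O)(OCC)OCC | starting material
6 | ethyl (E)-3-[3-methoxy-4-(methylsulfonyloxy)phenyl]prop-2-enoate | CCOC(=O)/C=C/c1ccc(OS(C)(=O)=O)c(OC)c1 | intermediate
7 | (E)-3-[3-methoxy-4-(methylsulfonyloxy)phenyl]prop-2-en-1-ol | OC/C=C/c1ccc(OS(C)(=O)=O)c(OC)c1 | intermediate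
8 | methyl (E)-3-[3-methoxy-4-(methylsulfonyloxy)phenyl]prop-2-en-1-yl carbonate | COC(=O)OC/C=C/c1ccc(OS(C)(=O)=O)c(OC)c1 | intermediate
9 | lithium 2-iodo-6-methoxy-4-(methoxycarbonyl)phenolate (aryloxide of 2, formed in the flask, not isolated) | COC(=O)c1cc(I)c([O-])c(OC)c1.[Li+] | intermediate
10 | methyl 3-iodo-5-methoxy-4-{[(1S)-1-(3-methoxy-4-(methylsulfonyloxy)phenyl)prop-2-en-1-yl]oxy}benzoate | COC(=O)c1cc(OC)c(O[C@@H](C=C)c2ccc(OS(C)(=O)=O)c(OC)c2)c(I)c1 | intermediate
11 | methyl (2S,3R)-3-(hydroperoxymethyl)-7-methoxy-2-[3-methoxy-4-(methylsulfonyloxy)phenyl]-2,3-dihydro-1-benzofuran-5-carboxylate (formed in the flask, not isolated) | COC(=O)c1cc(OC)c2c(c1)[C@H](COO)[C@@H](c1ccc(OS(C)(=O)=O)c(OC)c1)O2 | intermediate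
12 | methyl (2S,3R)-3-(hydroxymethyl)-7-methoxy-2-[3-methoxy-4-(methylsulfonyloxy)phenyl]-2,3-dihydro-1-benzofuran-5-carboxylate | COC(=O)c1cc(OC)c2c(c1)[C@H](CO)[C@@H](c1ccc(OS(C)(=O)=O)c(OC)c1)O2 | intermediate
13 | curlignan, methyl (2S,3R)-2-(4-hydroxy-3-methoxyphenyl)-3-(hydroxymethyl)-7-methoxy-2,3-dihydro-1-benzofuran-5-carboxylate | COC(=O)c1cc(OC)c2c(c1)[C@H](CO)[C@@H](c1ccc(O)c(OC)c1)O2 | target

## Step count and least certain steps

Total step count: 8. Longest linear sequence: 7 steps (steps 2 to 8, from vanillin 3); step 1 is a one-step side branch that joins at step 6.

**Step 7 (key step).** Three processes may intervene.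
- Hydrogen transfer from Bu3SnH to the C9 radical may compete with oxygen capture if the local concentration of Bu3SnH is too high, and the chain may stall if it is too low, because oxygen retards the tin chain.
- The C9 peroxyl radical may abstract the doubly activated hydrogen on C2 through a six-membered transition state before it is reduced, which would degrade the C2 centre.
- Facial selectivity at C3 may be incomplete, since the transition state of an aryl radical closure is early and flat.

Fallback: capture the C9 radical with a persistent nitroxide instead of oxygen and cleave the N–O bond in a separate step. Setting out from 10, Bu3SnH and TEMPO (excess) in benzene at 60–70 °C should give the alkoxyamine methyl (2S,3R)-7-methoxy-2-[3-methoxy-4-(methylsulfonyloxy)phenyl]-3-{[(2,2,6,6-tetramethylpiperidin-1-yl)oxy]methyl}-2,3-dihydro-1-benzofuran-5-carboxylate F1. Zn dust in AcOH/THF/H2O then reduces the O–N bond and the route is rejoined at 12. This path has no peroxyl intermediate. The ring-closing transition state is the same, so if selectivity is the problem the C3 epimers are separated at 12.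

**Step 6.** The aryloxide 9 is flanked by iodine and methoxy and is electron-poor. Attack on the allyl complex may be slow, and the catalyst may re-ionise the product ether because its aryloxide is a good leaving group. Both would erode branched selectivity and enantiomeric purity. The methoxide released from the carbonate may also attack the mesylate if the mixture is heated for long.

Fallback: fix the configuration by epoxidation and form the ether with inversion. Setting out from 7, Sharpless asymmetric epoxidation (Ti(OiPr)4, L-(+)-diethyl tartrate, tBuOOH, 4 Å sieves, CH2Cl2, −20 °C) should give [(2S,3S)-3-[3-methoxy-4-(methylsulfonyloxy)phenyl]oxiran-2-yl]methanol F2. I2, PPh3 and imidazole convert it into (2R,3S)-2-(iodomethyl)-3-[3-methoxy-4-(methylsulfonyloxy)phenyl]oxirane F3. Zn dust in EtOH at reflux opens the epoxide reductively to (1R)-1-[3-methoxy-4-(methylsulfonyloxy)phenyl]prop-2-en-1-ol F4. A Mitsunobu reaction of F4 with phenol 2 (PPh3, DIAD, toluene, 0 °C) inverts the carbinol centre and rejoins the route at 10; carbonate 8 is then not needed.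

**Step 8.** Cleavage of the hindered guaiacyl mesylate may be slow. Forcing it risks transfer of a methyl group from the sulfonate ester by-product to the freed phenoxide, partial hydrolysis of the ester by adventitious water, and base-induced opening of O1–C2 through the quinone methide once ring B is a phenoxide.

Fallback: use hydroxide, which gives methanesulfonate and no alkylating agent, accept loss of the ester, and restore it. Setting out from 12, LiOH in THF/H2O at 40–50 °C should give (2S,3R)-2-(4-hydroxy-3-methoxyphenyl)-3-(hydroxymethyl)-7-methoxy-2,3-dihydro-1-benzofuran-5-carboxylic acid F5. Me3SiCHN2 in MeOH/PhMe at 0 °C, which esterifies a carboxylic acid much faster than it methylates a phenol, rejoins the route at 13.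

**Step 4.** The aluminium hydride may attack the S–O bond of the aryl mesylate or reduce the conjugated alkene if the temperature rises.

Fallback: avoid the ester and the aluminium hydride. Setting out from 4, Wittig homologation with Ph3P=CHCHO in toluene at 80 °C should give (E)-3-[3-methoxy-4-(methylsulfonyloxy)phenyl]prop-2-enal F6. Luche reduction (NaBH4, CeCl3·7H2O, MeOH, 0 °C) rejoins the route at 7; compounds 5 and 6 are then not needed.

## Further compounds

F1 | step 7 | methyl (2S,3R)-7-methoxy-2-[3-methoxy-4-(methylsulfonyloxy)phenyl]-3-{[(2,2,6,6-tetramethylpiperidin-1-yl)oxy]methyl}-2,3-dihydro-1-benzofuran-5-carboxylate | COC(=O)c1cc(OC)c2c(c1)[C@H](CON1C(C)(C)CCCC1(C)C)[C@@H](c1ccc(OS(C)(=O)=O)c(OC)c1)O2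
F2 | step 6 | [(2S,3S)-3-[3-methoxy-4-(methylsulfonyloxy)phenyl]oxiran-2-yl]methanol | OC[C@@H]1O[C@H]1c1ccc(OS(C)(=O)=O)c(OC)c1
F3 | step 6 | (2R,3S)-2-(iodomethyl)-3-[3-methoxy-4-(methylsulfonyloxy)phenyl]oxirane | IC[C@@H]1O[C@H]1c1ccc(OS(C)(=O)=O)c(OC)c1
F4 | step 6 | (1R)-1-[3-methoxy-4-(methylsulfonyloxy)phenyl]prop-2-en-1-ol | O[C@H](C=C)c1ccc(OS(C)(=O)=O)c(OC)c1
F5 | step 8 | (2S,3R)-2-(4-hydroxy-3-methoxyphenyl)-3-(hydroxymethyl)-7-methoxy-2,3-dihydro-1-benzofuran-5-carboxylic acid | OC(=O)c1cc(OC)c2c(c1)[C@H](CO)[C@@H](c1ccc(O)c(OC)c1)O2
F6 | step 4 | (E)-3-[3-methoxy-4-(methylsulfonyloxy)phenyl]prop-2-enal | O=C/C=C/c1ccc(OS(C)(=O)=O)c(OC)c1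
A1 | alternative 1 | methyl 3-{(1S,2R)-3-[(tert-butyldimethylsilyl)oxy]-1-[3-methoxy-4-(methoxymethoxy)phenyl]-1-(4,4,5,5-tetramethyl-1,3,2-dioxaborolan-2-yl)propan-2-yl}-5-methoxy-4-(methoxymethoxy)benzoate | COC(=O)c1cc(OC)c(OCOC)c(c1)[C@H](CO[Si](C)(C)C(C)(C)C)[C@@H](c1ccc(OCOC)c(OC)c1)B1OC(C)(C)C(C)(C)O1
A2 | alternative 1 | (E)-tert-butyldimethyl{[3-(4,4,5,5-tetramethyl-1,3,2-dioxaborolan-2-yl)prop-2-en-1-yl]oxy}silane | CC(C)(C)[Si](C)(C)OC/C=C/B1OC(C)(C)C(C)(C)O1
A3 | alternative 1 | methyl 3-methoxy-4-(methoxymethoxy)-5-{[(trifluoromethyl)sulfonyl]oxy}benzoate | COC(=O)c1cc(OC)c(OCOC)c(OS(=O)(=O)C(F)(F)F)c1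
A4 | alternative 1 | [3-methoxy-4-(methoxymethoxy)phenyl]lithium | [Li]c1ccc(OCOC)c(OC)c1
A5 | alternative 2 | methyl (2S,3R)-2-[4-(benzyloxy)-3-methoxyphenyl]-3-{[(tert-butyldimethylsilyl)oxy]methyl}-7-methoxy-2,3-dihydro-1-benzofuran-5-carboxylate | COC(=O)c1cc(OC)c2c(c1)[C@H](CO[Si](C)(C)C(C)(C)C)[C@@H](c1ccc(OCc3ccccc3)c(OC)c1)O2
A6 | alternative 2 | methyl 3-methoxy-2-oxo-2H-pyran-5-carboxylate | O=C1OC=C(C(=O)OC)C=C1OC
A7 | alternative 2 | trimethylsilyl ketene acetal of A8 (trans-2-aryl-3-(silyloxymethyl)-5-(trimethylsilyloxy)-2,3-dihydrofuran, configuration as in A8) | C[Si](C)(C)OC1=C[C@H](CO[Si](C)(C)C(C)(C)C)[C@@H](c2ccc(OCc3ccccc3)c(OC)c2)O1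
A8 | alternative 2 | (4R,5S)-5-[4-(benzyloxy)-3-methoxyphenyl]-4-{[(tert-butyldimethylsilyl)oxy]methyl}oxolan-2-one | O=C1C[C@H](CO[Si](C)(C)C(C)(C)C)[C@@H](c2ccc(OCc3ccccc3)c(OC)c2)O1
A9 | alternative 3 | methyl (2S,3R)-2-[4-(benzyloxy)-3-methoxyphenyl]-5-bromo-7-methoxy-2,3-dihydro-1-benzofuran-3-carboxylate (cis) | Brc1cc(OC)c2c(c1)[C@@H](C(=O)OC)[C@@H](c1ccc(OCc3ccccc3)c(OC)c1)O2
A10 | alternative 3 | methyl 2-{2-[(4-(benzyloxy)-3-methoxyphenyl)methoxy]-5-bromo-3-methoxyphenyl}-2-diazoacetate | COC(=O)C(=[N+]=[N-])c1cc(Br)cc(OC)c1OCc1ccc(OCc2ccccc2)c(OC)c1
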